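4 questions stood before me: which flask held most target, and how much each held.

* the best flask by amount of target, in percent of the starting material charged; "all alike" if 1.5 percentage points covers them all (Saturday's / Monday's / Thursday's / all alike)
* amount of target at the end, in percent of the starting material charged, Saturday's
* amount of target at the end, in percent of the starting material charged, Monday's
* amount of target at the end, in percent of the starting material charged, Thursday's

| flask | starting material | second substrate | reagent | free catalyst | temperature | remark | time |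
|---|---|---|---|---|---|---|---|
| gamma | 0.54 M | 0.40 M | 0.64 M | 2.6 mM | 15 °C | run made earlier |  |
| eta | 1.2 M | 0.40 M | 0.64 M | 2.6 mM | 48 °C | run made earlier |  |
| theta | 0.80 M | 0.80 M | 0.64 M | 2.6 mM | 15 °C | run made earlier |  |
| Saturday's | 0.80 M | 0.400 M | 0.640 M | 2.6 mM | 30 °C |  | 8.0 min |
| Monday's | 0.80 M | 0.400 M | 0.640 M | 2.6 mM | 0 °C |  | 8.0 min |
| Thursday's | 0.80 M | 0.400 M | 0.640 M | 2.6 mM | 60 °C |  | 8.0 min |

| run | time / min | target / % |
|---|---|---|
| gamma | 0.833 | 40.5 |
| gamma | 3.00 | 37.8 |
| gamma | 5.00 | 37.8 |
| gamma | 6.00 | 37.8 |
| gamma | 10.0 | 37.5 |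
| gamma | 12.0 | 37.6 |
| gamma | 15.0 | 37.7 |
| eta | 0.417 | 34.0 |
| eta | 1.00 | 33.8 |
| eta | 1.33 | 33.9 |
| eta | 2.00 | 33.9 |
| eta | 2.50 | 33.7 |
| eta | 3.00 | 33.6 |
| theta | 1.33 | 20.0 |
| theta | 4.00 | 19.6 |
| theta | 8.00 | 20.2 |
| theta | 12.0 | 19.8 |
| theta | 15.0 | 19.6 |

(standard deviation of a reading: 0.3 percentage points)



In the gamma run target fell from 40.5% at 0.833 min to 37.7% at 15.0 min, so I took target to be able to go back to starting material and reagent. Theta, with 0.80 M of second substrate, gave 19.6%, so I guessed that second substrate takes reagent one for one into second product. Taking gamma's 0.40 M of second substrate as turned wholly into second product, I had 0.0364 M of reagent left at the plateau, and from that 16.6 M⁻¹. This balance number, c(target)/(c(starting material)·c(reagent)) at the point where the forward and backward rates of target cancel, is the equilibrium constant of that step, and I kept it unchanged with temperature.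

For Monday's flask I took the forward rate to go with c(starting material)·c(reagent). With 0.240 M of reagent free of the second substrate, the rates cancel at 0.218 M of target. By then the starting material has slowed the forward rate by a factor 1.37 and the reagent by a factor 28.5. That makes 27.2% for Monday's. But eta's last reading, 0.403 M of target, leaves room for 0.237 M of second product by my one-for-one guess, so on that guess some second substrate stayed over in the eta run. For Saturday's and Thursday's I gave no figure.

The forecast said Saturday's 43.5%, Monday's 36% and Thursday's 52%, with Thursday's best, on the ground that “the sink is exothermic and heat favours target”. Its Monday's figure stands above mine.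

The simulation gave Saturday's 36.4%, Monday's 27.0% and Thursday's 45.2%, so Thursday's was best.

    starting material + free catalyst ⇌ catalyst intermediate A (K = 2.60 M⁻¹, k = 120 M⁻¹ s⁻¹, Ea = 39.0 kJ mol⁻¹, ΔH = 34.0 kJ mol⁻¹)
    reagent + catalyst intermediate B → free catalyst + second product (k = 48.0 M⁻¹ s⁻¹, Ea = 48.0 kJ mol⁻¹)
    catalyst intermediate B → spent catalyst (k = 0.00950 s⁻¹, Ea = 74.0 kJ mol⁻¹)
    second substrate + free catalyst ⇌ catalyst intermediate B (K = 220 M⁻¹, k = 47.0 M⁻¹ s⁻¹, Ea = 47.0 kJ mol⁻¹, ΔH = −19.0 kJ mol⁻¹)
    reagent + catalyst intermediate A ⇌ free catalyst + target (K = 5.80, k = 8.90 M⁻¹ s⁻¹, Ea = 52.0 kJ mol⁻¹, ΔH = −32.0 kJ mol⁻¹)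
    (constants at 0 °C)

Monday's ended with 0% of its second substrate left, 0.400 M of second product and 27.0% of target, against my 27.2%. Thursday's kept 38% of its second substrate, with 100% of its catalyst as spent catalyst, and its 45.2% lies above that reckoning. The neighbour like Thursday's but with 1.1 M of reagent ended with 0% of second substrate and 0.398 M of second product. The same balance number, with 0.700 M of reagent free, gives 70.0%, and that flask held 70.7%.

The numbers in the tables come from a simulation with made-up constants; scatter was added.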